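**Strategy.** The route rests on closing the 2,2-dimethyl-2H-pyran ring of the chromene unit at its O1–C2 bond by an oxa-6π electrocyclization. Heating 5-bromo-3-methoxybenzene-1,2-diol, a free catechol, with 3-methylbut-2-enal first joins C4 to C4a by condensation. This gives an ortho-quinone methide (a 1-oxatriene) that closes O1–C2 in the same operation, so both bonds of the pyran ring arise without protecting groups. The step exploits that the oxygen on C8a (C3' of ring B) has one free ortho carbon, C4a (C2'), para to the C7 methoxy group, whereas the neighbouring C8 hydroxyl has none. The 5-bromochromene is then joined to a 3-iodochromone (rings A and C) by borylation/Suzuki coupling.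

Key step: step 2

Remark: the target has no stereocentre. Compounds 1, 4 and 7 are taken as commercially available. Chromene numbering (O1, C2, C3, C4, C4a, C5 to C8, C8a) is used for the ring B unit, and benzene numbering (C1 to C6, hydroxyls on C1 and C2, methoxy on C3, bromine on C5) for catechol 3.

**Route**

Step 1
Reactants: 1 5-bromo-2-hydroxy-3-methoxybenzaldehyde
Product: 3 5-bromo-3-methoxybenzene-1,2-diol, via aryl formate 2 (not isolated)
Conditions: 30% aq. H2O2, 1 M NaOH, THF/H2O, 0 °C to rt, N2; then 2 M HCl
Reagents that add atoms: hydrogen peroxide, OO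
Why: Dakin oxidation, in which hydroperoxide adds to the aldehyde next to the phenoxide, the aryl group migrates to oxygen to give formate 2, and saponification in the same flask should deliver the catechol with the aryl bromide untouched.

Step 2
Reactants: 3 5-bromo-3-methoxybenzene-1,2-diol; 4 3-methylbut-2-enal
Product: 6 5-bromo-7-methoxy-2,2-dimethyl-2H-chromen-8-ol, via ortho-quinone methide 5 (not isolated)
Conditions: 4 (3 equiv), ethylenediammonium diacetate (EDDA, 20 mol %), xylenes, 140 °C, Ar
Reagents that add atoms: none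
Why: EDDA converts enal 4 into its iminium ion, C6 of 3 (ortho to the C1 hydroxyl and para to the C3 methoxy group) adds to it in a Knoevenagel-type condensation, and loss of the amine gives ortho-quinone methide 5, a 1-oxatriene that closes by thermal oxa-6π electrocyclization to form the O1–C2 bond of the chromene and restore the arene. The closest known reaction type is the domino condensation/oxa-6π electrocyclization (formal [3+3] annulation) of phenols and resorcinols with 3-methylbut-2-enal. The pyran ring closes in a pericyclic, disrotatory six-electron mode, so the quaternary C2 is reached without ionic substitution at a tertiary carbon. No stereocentre is formed, since C2 carries two methyl groups. The step needs C–C bond formation at C6 and ring closure through the C1 oxygen only; this is secured because the C2 hydroxyl, flanked by C1–OH and C3–OMe, has no free ortho carbon and cannot give a cyclizable quinone methide, while reversible adducts at C4 or at oxygen are drained by the irreversible, aromatizing electrocyclization. The C5 bromine should additionally push the dienyl chain of 5 toward the carbonyl side, the geometry required for closure.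

Step 3
Reactants: 7 1-(2,4-dihydroxyphenyl)ethan-1-one
Product: 8 1-[2-hydroxy-4-(methoxymethoxy)phenyl]ethan-1-one
Conditions: MOMCl (1.1 equiv), K2CO3, acetone, 0 °C to rt
Reagents that add atoms: chloromethyl methyl ether, COCCl
Why: O-alkylation (MOM protection) should occur only at the 4-hydroxyl, because the 2-hydroxyl is held in a hydrogen bond to the ketone and is much less nucleophilic.

Step 4
Reactants: 8 1-[2-hydroxy-4-(methoxymethoxy)phenyl]ethan-1-one
Product: 9 (2E)-3-(dimethylamino)-1-[2-hydroxy-4-(methoxymethoxy)phenyl]prop-2-en-1-one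
Conditions: DMF-DMA (2 equiv), toluene, 95 °C
Reagents that add atoms: N,N-dimethylformamide dimethyl acetal, COC(OC)N(C)C
Why: Condensation of the methyl ketone with the amide acetal should give the (E)-enaminone, the MOM ether preventing O-methylation of the 4-oxygen by the reagent.

Step 5
Reactants: 9 (2E)-3-(dimethylamino)-1-[2-hydroxy-4-(methoxymethoxy)phenyl]prop-2-en-1-one
Product: 10 3-iodo-7-(methoxymethoxy)-4H-chromen-4-one
Conditions: I2 (2 equiv), pyridine, CHCl3, rt; aq. Na2S2O3 work-up
Reagents that add atoms: iodine, II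
Why: Iodine-mediated cyclization of a 2-hydroxyaryl enaminone, in which α-iodination, attack of the phenol on the iminium carbon and loss of dimethylamine should give the 3-iodochromone, pyridine buffering the medium so that the MOM ether survives.

Step 6
Reactants: 6 5-bromo-7-methoxy-2,2-dimethyl-2H-chromen-8-ol; 10 3-iodo-7-(methoxymethoxy)-4H-chromen-4-one
Product: 12 3-(8-hydroxy-7-methoxy-2,2-dimethyl-2H-chromen-5-yl)-7-(methoxymethoxy)-4H-chromen-4-one, via pinacol boronate 11 (not isolated)
Conditions: 6 (1.2 equiv), B2pin2 (1.3 equiv), KOAc (3 equiv), Pd(dppf)Cl2·CH2Cl2 (5 mol %), 1,4-dioxane, 90 °C; then 10 (1.0 equiv), 2 M aq. K2CO3, 70 °C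
Reagents that add atoms: bis(pinacolato)diboron, CC1(C)OB(OC1(C)C)B1OC(C)(C)C(C)(C)O1 (its boron is carried by intermediate 11 only, none remains in 12)
Why: One-pot Miyaura borylation of the aryl bromide followed by Suzuki–Miyaura coupling of 11 with the reactive C–I bond of 10 should form the C3–C1' bond of the isoflavone, the free phenol, the chromene alkene and the MOM ether all tolerating acetate and carbonate bases.

Step 7
Reactants: 12 3-(8-hydroxy-7-methoxy-2,2-dimethyl-2H-chromen-5-yl)-7-(methoxymethoxy)-4H-chromen-4-one
Product: 13 7-hydroxy-3-(8-hydroxy-7-methoxy-2,2-dimethyl-2H-chromen-5-yl)-4H-chromen-4-one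
Conditions: HCl (1.25 M in MeOH), MeOH/THF, 45 °C
Reagents that add atoms: none
Why: Acid-catalysed acetal exchange should transfer the methoxymethyl group to methanol and free the 7-hydroxyl under conditions mild enough for the 2,2-dimethylchromene and the chromone.

**Compound list**

1 | 5-bromo-2-hydroxy-3-methoxybenzaldehyde | O=Cc1cc(Br)cc(OC)c1O | starting material
2 | 5-bromo-2-hydroxy-3-methoxyphenyl formate | O=COc1cc(Br)cc(OC)c1O | intermediate
3 | 5-bromo-3-methoxybenzene-1,2-diol | Oc1cc(Br)cc(OC)c1O | intermediate
4 | 3-methylbut-2-enal | CC(C)=CC=O | starting material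
5 | (6E)-5-bromo-2-hydroxy-3-methoxy-6-(3-methylbut-2-en-1-ylidene)cyclohexa-2,4-dien-1-one | CC(C)=C/C=C1\C(=O)C(O)=C(OC)C=C1Br | intermediate
6 | 5-bromo-7-methoxy-2,2-dimethyl-2H-chromen-8-ol | COc1cc(Br)c2c(c1O)OC(C)(C)C=C2 | intermediate
7 | 1-(2,4-dihydroxyphenyl)ethan-1-one | CC(=O)c1ccc(O)cc1O | starting material
8 | 1-[2-hydroxy-4-(methoxymethoxy)phenyl]ethan-1-one | CC(=O)c1ccc(OCOC)cc1O | intermediate
9 | (2E)-3-(dimethylamino)-1-[2-hydroxy-4-(methoxymethoxy)phenyl]prop-2-en-1-one | CN(C)/C=C/C(=O)c1ccc(OCOC)cc1O | intermediate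
10 | 3-iodo-7-(methoxymethoxy)-4H-chromen-4-one | COCOc1ccc2c(c1)occ(I)c2=O | intermediate
11 | 7-methoxy-2,2-dimethyl-5-(4,4,5,5-tetramethyl-1,3,2-dioxaborolan-2-yl)-2H-chromen-8-ol | COc1cc(B2OC(C)(C)C(C)(C)O2)c2c(c1O)OC(C)(C)C=C2 | intermediate
12 | 3-(8-hydroxy-7-methoxy-2,2-dimethyl-2H-chromen-5-yl)-7-(methoxymethoxy)-4H-chromen-4-one | COc1cc(-c2coc3cc(OCOC)ccc3c2=O)c2c(c1O)OC(C)(C)C=C2 | intermediate
13 | 7-hydroxy-3-(8-hydroxy-7-methoxy-2,2-dimethyl-2H-chromen-5-yl)-4H-chromen-4-one | COc1cc(-c2coc3cc(O)ccc3c2=O)c2c(c1O)OC(C)(C)C=C2 | target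

**Step count and risks**

Total step count: 7. Longest linear sequence: 5 (steps 3, 4, 5, 6 and 7, from 7 to 13); the ring B branch (steps 1, 2, 6 and 7) is 4 steps long.

Steps most likely to fail:

1. Step 2 (key step). The C-alkylation at C6, which is flanked by the bromine, may be slow. The enal may then be lost to self-condensation, or the catechol may be tied up in reversible acetal formation across its two hydroxyls, so that conversion to the chromene stalls. The fallback sets out from 1 and comes back at 6, replacing the condensation by an aryl propargyl ether rearrangement. The hydroxyl of 1 would be protected (MOMCl, i-Pr2NEt, CH2Cl2) to give 5-bromo-3-methoxy-2-(methoxymethoxy)benzaldehyde F1. Baeyer–Villiger oxidation (mCPBA, CH2Cl2) would give 5-bromo-3-methoxy-2-(methoxymethoxy)phenyl formate F2, and methanolysis (K2CO3, MeOH) would give 5-bromo-3-methoxy-2-(methoxymethoxy)phenol F3. Its single free hydroxyl would be alkylated with 3-chloro-3-methylbut-1-yne (DBU, CuCl2 cat., MeCN, 0 °C) to 5-bromo-1-methoxy-2-(methoxymethoxy)-3-[(2-methylbut-3-yn-2-yl)oxy]benzene F4. Heating (N,N-diethylaniline, 190 °C) should trigger the propargyl Claisen rearrangement, 1,5-hydrogen shift and oxa-6π closure at the only free ortho carbon to give 5-bromo-7-methoxy-8-(methoxymethoxy)-2,2-dimethyl-2H-chromene F5. HCl in MeOH would then return 6.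

2. Step 6. Borylation of the electron-rich, ortho-substituted aryl bromide bearing a free phenol may be incomplete. The boronate may undergo protodeboronation, or the chromone may be opened by base in the hot aqueous stage, and homocoupling may consume the partners. The fallback sets out from 6 and comes back at 12; it generates the nucleophile by halogen–lithium exchange on a protected phenol and couples an isolated boronate. Silylation (TBSCl, imidazole, DMF) would give tert-butyl[(5-bromo-7-methoxy-2,2-dimethyl-2H-chromen-8-yl)oxy]dimethylsilane F6. Bromine–lithium exchange (n-BuLi, THF, −78 °C) would give the aryllithium F7, and trapping with 2-isopropoxy-4,4,5,5-tetramethyl-1,3,2-dioxaborolane would give the isolated silyl-protected pinacol boronate F8. Suzuki coupling with 10 (Pd(PPh3)4, aq. Na2CO3, DME, 80 °C) would give the silyl-protected isoflavone F9, and TBAF in THF at 0 °C would return 12.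

3. Step 7. Acid may add methanol or water across the C3=C4 bond of the chromene, or open the pyran ring, faster than it cleaves the MOM ether on the electron-poor chromone oxygen. The fallback sets out from 10 and comes back at 13; it moves the acid step ahead of the coupling and ends with a basic deprotection. Treating 10 with HCl in MeOH (no chromene present) would give 7-hydroxy-3-iodo-4H-chromen-4-one F10. Acylation (pivaloyl chloride, Et3N, CH2Cl2) would give 3-iodo-4-oxo-4H-chromen-7-yl pivalate F11. Coupling with boronate 11, generated from 6 as in step 6 (aq. K3PO4 in the second stage, 60 °C), would give the 7-O-pivaloyl isoflavone F12. Methanolysis (K2CO3, MeOH, rt) would deliver 13; any pivalate lost during the coupling would lead to the same compound.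

**Further compounds**

F1 | step 2 | 5-bromo-3-methoxy-2-(methoxymethoxy)benzaldehyde | COCOc1c(C=O)cc(Br)cc1OC
F2 | step 2 | 5-bromo-3-methoxy-2-(methoxymethoxy)phenyl formate | COCOc1c(OC=O)cc(Br)cc1OC
F3 | step 2 | 5-bromo-3-methoxy-2-(methoxymethoxy)phenol | COCOc1c(O)cc(Br)cc1OC
F4 | step 2 | 5-bromo-1-methoxy-2-(methoxymethoxy)-3-[(2-methylbut-3-yn-2-yl)oxy]benzene | COCOc1c(OC(C)(C)C#C)cc(Br)cc1OC
F5 | step 2 | 5-bromo-7-methoxy-8-(methoxymethoxy)-2,2-dimethyl-2H-chromene | COCOc1c(OC)cc(Br)c2c1OC(C)(C)C=C2
F6 | step 6 | tert-butyl[(5-bromo-7-methoxy-2,2-dimethyl-2H-chromen-8-yl)oxy]dimethylsilane | COc1cc(Br)c2c(c1O[Si](C)(C)C(C)(C)C)OC(C)(C)C=C2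
F7 | step 6 | [8-(tert-butyldimethylsilyloxy)-7-methoxy-2,2-dimethyl-2H-chromen-5-yl]lithium | COc1cc([Li])c2c(c1O[Si](C)(C)C(C)(C)C)OC(C)(C)C=C2
F8 | step 6 | tert-butyl{[7-methoxy-2,2-dimethyl-5-(4,4,5,5-tetramethyl-1,3,2-dioxaborolan-2-yl)-2H-chromen-8-yl]oxy}dimethylsilane | COc1cc(B2OC(C)(C)C(C)(C)O2)c2c(c1O[Si](C)(C)C(C)(C)C)OC(C)(C)C=C2
F9 | step 6 | 3-[8-(tert-butyldimethylsilyloxy)-7-methoxy-2,2-dimethyl-2H-chromen-5-yl]-7-(methoxymethoxy)-4H-chromen-4-one | COc1cc(-c2coc3cc(OCOC)ccc3c2=O)c2c(c1O[Si](C)(C)C(C)(C)C)OC(C)(C)C=C2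
F10 | step 7 | 7-hydroxy-3-iodo-4H-chromen-4-one | Oc1ccc2c(c1)occ(I)c2=O
F11 | step 7 | 3-iodo-4-oxo-4H-chromen-7-yl pivalate | CC(C)(C)C(=O)Oc1ccc2c(c1)occ(I)c2=O
F12 | step 7 | 3-(8-hydroxy-7-methoxy-2,2-dimethyl-2H-chromen-5-yl)-4-oxo-4H-chromen-7-yl pivalate | COc1cc(-c2coc3cc(OC(=O)C(C)(C)C)ccc3c2=O)c2c(c1O)OC(C)(C)C=C2
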